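**Plan**
- Retrosynthesis cuts, in one operation, the ring C bond C4–C4a and the two aryl–prenyl bonds (C8–CH2 and C3'–CH2), all three traced back to C–Br; then the ether bond O1–C2; then C2–C3 (allyl addition to the ring B aldehyde), C4 being the inner carbon of a trimmed allyl group.
- Enabling feature: in ring A, C4a and C8 are the two carbons ortho to C8a–O1, each between two oxygen-bearing carbons. In a 2,6-dibromo-3,5-dioxygenated phenyl ether they are interchangeable by rotation about C8a–O1, so the lithiated carbon that closes ring C becomes C4a and the other is C8. C3' of ring B sits ortho to the 4'-methoxy group.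
- Forward order: ring A is made as the symmetric dibromophenol; the ring B aldehyde is allylated; the two are joined by Mitsunobu etherification; the alkene is cut to the acid and turned into the Weinreb amide; one pot then closes ring C and places both prenyl groups; acid removes the MOM groups.
- Stereochemistry: C2 is set as (R) by reagent-controlled Brown allylation and inverted once to (S) in the Mitsunobu step. No later step breaks a bond at C2, and the C4 ketone is unmasked only after all base is quenched.

Key step: step 8

Remark: flavanone numbering is used (O1, C2, C3, C4, C4a, C5 to C8, C8a; ring B primed); prenyl = 3-methylbut-2-enyl, MOM = methoxymethyl.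

**Route**

Step 1
Reactants: 1 phloroglucinol (benzene-1,3,5-triol)
Product: 2 3,5-bis(methoxymethoxy)phenol
Conditions: NaH (2.0 equiv), MOMCl (2.0 equiv), DMF, 0 °C to rt
Reagents that add atoms: chloromethyl methyl ether (MOMCl) COCCl
Why: Statistical Williamson-type O-alkylation of three equivalent phenols should give the bis-MOM ether as the main fraction, with the mono- and tris-ethers separable and recyclable.

Step 2
Reactants: 2 3,5-bis(methoxymethoxy)phenol
Product: 3 2,6-dibromo-3,5-bis(methoxymethoxy)phenol
Conditions: NBS (2.05 equiv), i-Pr2NH (10 mol%), CH2Cl2, −78 to 0 °C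
Reagents that add atoms: N-bromosuccinimide O=C1CCC(=O)N1Br
Why: Amine-catalysed ortho-selective electrophilic bromination of a phenol should place bromine at both positions next to the free OH, while C4 is shielded between two MOM ethers.

Step 3
Reactants: 4 3-bromo-4-methoxybenzaldehyde
Product: 6 (R)-1-(3-bromo-4-methoxyphenyl)but-3-en-1-ol, via borinate ester 5 (not isolated)
Conditions: (+)-Ipc2B(allyl) [from (−)-α-pinene], Et2O, −78 °C; then NaOH, H2O2, 0 °C to rt
Reagents that add atoms: (+)-B-allyldiisopinocampheylborane C=CCB([C@H]1C[C@H]2C[C@@H]([C@@H]1C)C2(C)C)[C@H]1C[C@H]2C[C@@H]([C@@H]1C)C2(C)C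
Why: Brown allylation transfers the allyl group through a closed chair transition state in which the isopinocampheyl groups select the aldehyde face that leads to the (R)-carbinol (reagent control), and oxidative work-up frees 6 from borinate 5.

Step 4
Reactants: 3 2,6-dibromo-3,5-bis(methoxymethoxy)phenol, 6 (R)-1-(3-bromo-4-methoxyphenyl)but-3-en-1-ol
Product: 7 (S)-2,4-dibromo-3-[1-(3-bromo-4-methoxyphenyl)but-3-enyloxy]-1,5-bis(methoxymethoxy)benzene
Conditions: PPh3, DIAD, toluene (about 1 M), 0 °C to rt
Reagents that add atoms: none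
Why: In this Mitsunobu etherification the acidic dibromophenol protonates the betaine and its phenoxide displaces the alkoxyphosphonium by SN2 with inversion, turning (R)-6 into (S)-7; the meta bromine on ring B tempers benzylic ionization and the homoallylic alcohol has no carbonyl-activated hydrogen for elimination.

Step 5
Reactants: 7 (S)-2,4-dibromo-3-[1-(3-bromo-4-methoxyphenyl)but-3-enyloxy]-1,5-bis(methoxymethoxy)benzene
Product: 9 (S)-3-(3-bromo-4-methoxyphenyl)-3-[2,6-dibromo-3,5-bis(methoxymethoxy)phenoxy]propanal, via 1,2-diol 8 (not isolated)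
Conditions: OsO4 (2 mol%), NaIO4 (4 equiv), 2,6-lutidine, dioxane/H2O, rt; crude product used directly
Reagents that add atoms: osmium tetroxide O=[Os](=O)(=O)=O (catalytic oxygen carrier); sodium periodate [Na+].[O-]I(=O)(=O)=O (terminal oxidant)
Why: In this Lemieux–Johnson oxidation OsO4 dihydroxylates the only alkene (no prenyl group is present yet) and periodate cleaves diol 8 to the aldehyde, the buffered base-free medium avoiding beta-elimination of the aryloxide.

Step 6
Reactants: 9 (S)-3-(3-bromo-4-methoxyphenyl)-3-[2,6-dibromo-3,5-bis(methoxymethoxy)phenoxy]propanal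
Product: 10 (S)-3-(3-bromo-4-methoxyphenyl)-3-[2,6-dibromo-3,5-bis(methoxymethoxy)phenoxy]propanoic acid
Conditions: NaClO2, NaH2PO4, 2-methyl-2-butene, t-BuOH/H2O, 0 °C to rt
Reagents that add atoms: sodium chlorite [Na+].[O-]Cl=O
Why: Pinnick oxidation works in acidic buffer, so no enolate forms and the aryloxide is not lost, while 2-methyl-2-butene scavenges HOCl and protects the electron-rich rings from chlorination.

Step 7
Reactants: 10 (S)-3-(3-bromo-4-methoxyphenyl)-3-[2,6-dibromo-3,5-bis(methoxymethoxy)phenoxy]propanoic acid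
Product: 12 (S)-3-(3-bromo-4-methoxyphenyl)-3-[2,6-dibromo-3,5-bis(methoxymethoxy)phenoxy]-N-methoxy-N-methylpropanamide, via acyl imidazolide 11 (not isolated)
Conditions: CDI, CH2Cl2, 0 °C; then MeNHOMe·HCl, 0 °C to rt
Reagents that add atoms: N,O-dimethylhydroxylamine hydrochloride CNOC.Cl; 1,1'-carbonyldiimidazole O=C(n1ccnc1)n1ccnc1 (its imidazole stays only in 11)
Why: Weinreb amide formation through acyl imidazolide 11 should be faster than enolization of 11 by the weak base imidazole, so the aryloxy group and the C2 configuration are kept.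

Step 8
Reactants: 12 (S)-3-(3-bromo-4-methoxyphenyl)-3-[2,6-dibromo-3,5-bis(methoxymethoxy)phenoxy]-N-methoxy-N-methylpropanamide
Product: 15 (S)-5,7-bis(methoxymethoxy)-2-[4-methoxy-3-(3-methylbut-2-enyl)phenyl]-8-(3-methylbut-2-enyl)chroman-4-one, via trilithiated cyclized hemiaminal 13 (not isolated), via diprenylated lithium hemiaminal 14 (not isolated)
Conditions: t-BuLi (6.2 equiv), THF, −78 °C; CuBr·SMe2 (20 mol%), prenyl bromide (4 equiv), −78 to −20 °C; sat. aq NH4Cl
Reagents that add atoms: prenyl bromide (1-bromo-3-methylbut-2-ene) CC(C)=CCBr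
Why: Three bromine–lithium exchanges (t-BuLi, two equivalents per bromine) give a trilithiated species in which one of the two equivalent ring A aryllithiums ortho to O1 adds to the Weinreb carbonyl and forms the C4–C4a bond, giving the chelated lithium hemiaminal 13; the aryllithiums left at C8 and C3' are then alkylated at the primary carbon of prenyl bromide (CuBr·SMe2 catalysis) to give 14, and only the aqueous quench releases the ketone. The closest known reaction types are the Parham cyclization of 2-bromoaryl ethers of 3-hydroxy Weinreb amides to chroman-4-ones and the C-prenylation of ortho-alkoxy aryllithiums. Ring C closes in a 6-exo-trig mode (aryl carbanion onto the amide carbonyl). No stereocenter is created in 15: C2 keeps the (S) configuration of 12 because no bond to C2 is broken and the C4 carbonyl stays masked as the hemiaminal while strong base is present, so neither enolization at C3 nor retro-oxa-Michael opening can occur. The step needs exchange to outrun addition of t-BuLi to the amide and deprotonation at C3, which is the usual order at −78 °C for aryl bromides flanked by oxygen substituents, and it needs prenyl groups at C8 and C3' only: the bromine positions fix this, since the two ring A bromines are interchangeable by rotation about the C8a–O1 bond and the one that does not cyclize is necessarily C8, while C6 carries hydrogen throughout. Attack at the primary (alpha) carbon of prenyl bromide is favoured by the hindered tertiary gamma carbon.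

Step 9
Reactants: 15 (S)-5,7-bis(methoxymethoxy)-2-[4-methoxy-3-(3-methylbut-2-enyl)phenyl]-8-(3-methylbut-2-enyl)chroman-4-one
Product: 16 (2S)-5,7-dihydroxy-2-[4-methoxy-3-(3-methylbut-2-enyl)phenyl]-8-(3-methylbut-2-enyl)chroman-4-one
Conditions: 3 M aq HCl, MeOH, 40 °C
Reagents that add atoms: none
Why: Acid-catalysed cleavage of the two MOM acetals at mild temperature should keep the C7 hydroxyl from adding to the C8 prenyl group, and without base C2 cannot epimerize through the chalcone.

**Compound list**

1 | phloroglucinol (benzene-1,3,5-triol) | Oc1cc(O)cc(O)c1 | starting material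
2 | 3,5-bis(methoxymethoxy)phenol | COCOc1cc(O)cc(OCOC)c1 | intermediate
3 | 2,6-dibromo-3,5-bis(methoxymethoxy)phenol | COCOc1cc(OCOC)c(Br)c(O)c1Br | intermediate
4 | 3-bromo-4-methoxybenzaldehyde | COc1ccc(C=O)cc1Br | starting material
5 | (R)-1-(3-bromo-4-methoxyphenyl)but-3-enyl diisopinocampheylborinate | C=CC[C@@H](OB([C@H]1C[C@H]2C[C@@H]([C@@H]1C)C2(C)C)[C@H]1C[C@H]2C[C@@H]([C@@H]1C)C2(C)C)c1ccc(OC)c(Br)c1 | intermediate (not isolated)
6 | (R)-1-(3-bromo-4-methoxyphenyl)but-3-en-1-ol | C=CC[C@@H](O)c1ccc(OC)c(Br)c1 | intermediate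
7 | (S)-2,4-dibromo-3-[1-(3-bromo-4-methoxyphenyl)but-3-enyloxy]-1,5-bis(methoxymethoxy)benzene | C=CC[C@H](Oc1c(Br)c(OCOC)cc(OCOC)c1Br)c1ccc(OC)c(Br)c1 | intermediate
8 | (4S)-4-(3-bromo-4-methoxyphenyl)-4-[2,6-dibromo-3,5-bis(methoxymethoxy)phenoxy]butane-1,2-diol (both C2 epimers) | OCC(O)C[C@H](Oc1c(Br)c(OCOC)cc(OCOC)c1Br)c1ccc(OC)c(Br)c1 | intermediate (not isolated)
9 | (S)-3-(3-bromo-4-methoxyphenyl)-3-[2,6-dibromo-3,5-bis(methoxymethoxy)phenoxy]propanal | O=CC[C@H](Oc1c(Br)c(OCOC)cc(OCOC)c1Br)c1ccc(OC)c(Br)c1 | intermediate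
10 | (S)-3-(3-bromo-4-methoxyphenyl)-3-[2,6-dibromo-3,5-bis(methoxymethoxy)phenoxy]propanoic acid | OC(=O)C[C@H](Oc1c(Br)c(OCOC)cc(OCOC)c1Br)c1ccc(OC)c(Br)c1 | intermediate
11 | (S)-3-(3-bromo-4-methoxyphenyl)-3-[2,6-dibromo-3,5-bis(methoxymethoxy)phenoxy]-1-(imidazol-1-yl)propan-1-one | O=C(C[C@H](Oc1c(Br)c(OCOC)cc(OCOC)c1Br)c1ccc(OC)c(Br)c1)n1ccnc1 | intermediate (not isolated)
12 | (S)-3-(3-bromo-4-methoxyphenyl)-3-[2,6-dibromo-3,5-bis(methoxymethoxy)phenoxy]-N-methoxy-N-methylpropanamide | CON(C)C(=O)C[C@H](Oc1c(Br)c(OCOC)cc(OCOC)c1Br)c1ccc(OC)c(Br)c1 | intermediate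
13 | lithium (2S)-8-lithio-2-(3-lithio-4-methoxyphenyl)-4-[methoxy(methyl)amino]-5,7-bis(methoxymethoxy)chroman-4-olate (C4 undefined) | CON(C)C1(O[Li])C[C@@H](c2ccc(OC)c([Li])c2)Oc2c([Li])c(OCOC)cc(OCOC)c21 | intermediate (not isolated)
14 | lithium (2S)-4-[methoxy(methyl)amino]-5,7-bis(methoxymethoxy)-2-[4-methoxy-3-(3-methylbut-2-enyl)phenyl]-8-(3-methylbut-2-enyl)chroman-4-olate (C4 undefined) | CON(C)C1(O[Li])C[C@@H](c2ccc(OC)c(CC=C(C)C)c2)Oc2c(CC=C(C)C)c(OCOC)cc(OCOC)c21 | intermediate (not isolated)
15 | (S)-5,7-bis(methoxymethoxy)-2-[4-methoxy-3-(3-methylbut-2-enyl)phenyl]-8-(3-methylbut-2-enyl)chroman-4-one | COc1ccc([C@@H]2CC(=O)c3c(OCOC)cc(OCOC)c(CC=C(C)C)c3O2)cc1CC=C(C)C | intermediate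
16 | (2S)-5,7-dihydroxy-2-[4-methoxy-3-(3-methylbut-2-enyl)phenyl]-8-(3-methylbut-2-enyl)chroman-4-one (CNP0223481.2) | COc1ccc([C@@H]2CC(=O)c3c(O)cc(O)c(CC=C(C)C)c3O2)cc1CC=C(C)C | target

**Step count and risks**

Total steps: 9. Longest linear sequence: 8 steps (steps 1, 2, 4, 5, 6, 7, 8, 9, from phloroglucinol).

The three steps most likely to fail:

(1) Step 8. Incomplete triple exchange, proton transfer to the aryllithiums before alkylation, or sluggish or gamma-selective alkylation at the hindered C8 lithium would give mixtures of mono-prenylated and protio products. The fallback separates ring closure from prenylation. It sets out from 12: with only 2.0 equiv of t-BuLi at −100 °C a ring A bromine should exchange first (its aryllithium lies between two oxygen-bearing carbons), and Parham cyclization followed by NH4Cl quench should give (S)-8-bromo-2-(3-bromo-4-methoxyphenyl)-5,7-bis(methoxymethoxy)chroman-4-one F1. A double Stille coupling of F1 with tributyl(3-methylbut-2-enyl)stannane (Pd(PPh3)4, DMF, 90 °C, neutral conditions) then returns to the route at 15.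

(2) Step 4. The phenoxide of 3 is flanked by two bromines, so the SN2 displacement may be slow enough for ionization of the benzylic alkoxyphosphonium (loss of enantiopurity) or elimination to the aryl diene to compete. The fallback forms the ether before the bromines are present. It sets out from 2 and 6: Mitsunobu coupling of the unhindered phenol 2 with 6 (PPh3, DIAD, toluene) should give (S)-1-[1-(3-bromo-4-methoxyphenyl)but-3-enyloxy]-3,5-bis(methoxymethoxy)benzene F2. Exhaustive ring A bromination (NBS, 3 equiv, CH2Cl2, −78 °C) should give (S)-2,4,6-tribromo-1-[1-(3-bromo-4-methoxyphenyl)but-3-enyloxy]-3,5-bis(methoxymethoxy)benzene F3. Regioselective bromine–lithium exchange of the one bromine flanked by two MOM ethers (n-BuLi, 1.0 equiv, THF, −100 °C; MeOH quench) then returns to the route at 7.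

(3) Step 2. Bromination at C4 (para to the hydroxyl) may compete with the second ortho bromination and give a mixture of dibromide isomers and tribromide. The fallback uses an unambiguous bromination followed by a selective removal. It sets out from 2: exhaustive bromination (NBS, 3.1 equiv) should give 2,4,6-tribromo-3,5-bis(methoxymethoxy)phenol F4. Treatment with n-BuLi (2.1 equiv, THF, −78 °C; the first equivalent forms the phenoxide, the second exchanges the bromine between the two MOM ethers) and MeOH quench returns to the route at 3.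

Further compounds
F1 | step 8 | (S)-8-bromo-2-(3-bromo-4-methoxyphenyl)-5,7-bis(methoxymethoxy)chroman-4-one | COc1ccc([C@@H]2CC(=O)c3c(OCOC)cc(OCOC)c(Br)c3O2)cc1Br
F2 | step 4 | (S)-1-[1-(3-bromo-4-methoxyphenyl)but-3-enyloxy]-3,5-bis(methoxymethoxy)benzene | C=CC[C@H](Oc1cc(OCOC)cc(OCOC)c1)c1ccc(OC)c(Br)c1
F3 | step 4 | (S)-2,4,6-tribromo-1-[1-(3-bromo-4-methoxyphenyl)but-3-enyloxy]-3,5-bis(methoxymethoxy)benzene | C=CC[C@H](Oc1c(Br)c(OCOC)c(Br)c(OCOC)c1Br)c1ccc(OC)c(Br)c1
F4 | step 2 | 2,4,6-tribromo-3,5-bis(methoxymethoxy)phenol | COCOc1c(Br)c(O)c(Br)c(OCOC)c1Br
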